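Numbering (germacrane): ring C1–C10 with C1=C10(CH3) E, C3–O-angelate, C4(CH3)=C5 Z, C6–OAc, C7–iPr, C8H2, C9H2. Retrosynthetic cuts, in order: the two ester C–O bonds; C9–C10 together with C10–CH3; C2–C3; C6–C7.
Enabling feature: O3–C3–C2–C1=C10 is a homoallylic alcohol, that is, a 2,3-dihydrofuran ring (O3, C3, C2, C1, C10) opened at C10–O3. Restored as a temporary ring, it makes C10–H lithiable and C10–O3 a leaving group.
Event: C9 and C10 are bound as carbanions to one copper. The 1,2-shift of C9 from Cu to C10 closes the ten-membered ring, opens the temporary ring, sets E-C1=C10 by inversion at C10, frees O3 alone (O6 stays silylated) and leaves C10–Cu for the methyl group.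
Forward order of rings: butenolide (O6, C3, C4, C5, C6; it holds C4=C5 as Z from the start) → opened to the Z-enal → dihydrofuran → ten-membered carbocycle with loss of the dihydrofuran; then angelate at O3 and acetate at O6.
Stereochemistry: C7 and C6 come from one iminium-catalysed vinylogous Mukaiyama–Michael addition, and C3 from a chiral-phosphoric-acid-catalysed propargylboration. Both alkene geometries come from five-membered rings.
A polar closure is mandatory: C9 and C4=C5 form a hex-5-enyl array, so a C9 radical (decarboxylative or reductive nickel coupling) would close C9–C5 instead.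

Key step: step 10

Remark: the sense of induction of the catalysts in steps 2 and 7 is assigned by analogy with simpler aldehydes. Both catalysts are available in either enantiomeric form.

Step 1
Reactants: 1 3-methylfuran-2(5H)-one
Product: 2 3-methyl-2-(trimethylsilyloxy)furan
Conditions: TMSOTf, Et3N, Et2O, 0 °C
Reagents that add atoms: trimethylsilyl trifluoromethanesulfonate, C[Si](C)(C)OS(=O)(=O)C(F)(F)F
Why: Soft enolisation and O-silylation of the butenolide (silyl dienol ether formation) is driven by aromatisation to the 2-silyloxyfuran, whose C5 is the later C6.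

Step 2
Reactants: 2 3-methyl-2-(trimethylsilyloxy)furan; 3 (E)-4-methylpent-2-enal
Product: 5 (5R)-5-[(3S)-1-hydroxy-4-methylpentan-3-yl]-3-methylfuran-2(5H)-one, via butenolide aldehyde 4 (not isolated)
Conditions: (2S,5S)-5-benzyl-2-tert-butyl-3-methylimidazolidin-4-one·TfOH (20 mol %), H2O (2 equiv), CHCl3, −40 °C; then NaBH4, EtOH, 0 °C
Reagents that add atoms: none
Why: In this iminium-catalysed vinylogous Mukaiyama–Michael addition the benzyl and tert-butyl groups of the catalyst shield one face of the E-iminium ion, so that furan C5 attacks the open face of the β-carbon and sets C7 (S); C6 (R) follows from the relative topicity of the open transition state, which in this reaction class responds to acid co-catalyst and solvent, and NaBH4 then reduces only the aldehyde.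

Step 3
Reactants: 5 (5R)-5-[(3S)-1-hydroxy-4-methylpentan-3-yl]-3-methylfuran-2(5H)-one
Product: 6 (5R)-5-[(3S)-1-chloro-4-methylpentan-3-yl]-3-methylfuran-2(5H)-one
Conditions: PPh3, N-chlorosuccinimide, CH2Cl2, 0 °C → rt
Reagents that add atoms: N-chlorosuccinimide, O=C1CCC(=O)N1Cl
Why: Appel-type chlorination proceeds by SN2 at the primary carbon C9, and the chloride is chosen because it is inert to the aluminium, boron, molybdenum and amine reagents of steps 4 to 8.

Step 4
Reactants: 6 (5R)-5-[(3S)-1-chloro-4-methylpentan-3-yl]-3-methylfuran-2(5H)-one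
Product: 7 (2Z,4R,5S)-7-chloro-4-hydroxy-N-methoxy-N,2-dimethyl-5-(propan-2-yl)hept-2-enamide
Conditions: MeNH(OMe)·HCl, Me3Al, CH2Cl2, 0 °C → rt; Rochelle salt work-up, crude product used at once
Reagents that add atoms: N,O-dimethylhydroxylamine hydrochloride, CNOC.Cl
Why: Aminolysis of the lactone by the aluminium amide (Weinreb amide formation) cleaves only the acyl C3–O6 bond, so that C6 and the Z geometry of C4=C5 inherited from the ring are kept.

Step 5
Reactants: 7 (2Z,4R,5S)-7-chloro-4-hydroxy-N-methoxy-N,2-dimethyl-5-(propan-2-yl)hept-2-enamide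
Product: 8 (2Z,4R,5S)-4-(tert-butyldimethylsilyloxy)-7-chloro-N-methoxy-N,2-dimethyl-5-(propan-2-yl)hept-2-enamide
Conditions: TBSOTf, 2,6-lutidine, CH2Cl2, −78 → 0 °C
Reagents that add atoms: tert-butyldimethylsilyl trifluoromethanesulfonate, CC(C)(C)[Si](C)(C)OS(=O)(=O)C(F)(F)F
Why: Silyl ether formation with the reactive triflate caps the hindered C6 hydroxyl before it can close back onto the cis amide, and it gives a group that withstands organolithium and copper reagents.

Step 6
Reactants: 8 (2Z,4R,5S)-4-(tert-butyldimethylsilyloxy)-7-chloro-N-methoxy-N,2-dimethyl-5-(propan-2-yl)hept-2-enamide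
Product: 9 (2Z,4R,5S)-4-(tert-butyldimethylsilyloxy)-7-chloro-2-methyl-5-(propan-2-yl)hept-2-enal
Conditions: DIBAL-H, THF, −78 °C
Reagents that add atoms: none
Why: Hydride reduction of the Weinreb amide stops at the chelated tetrahedral intermediate and releases the Z-enal only on work-up, without touching the chloride or the silyl ether.

Step 7
Reactants: 9 (2Z,4R,5S)-4-(tert-butyldimethylsilyloxy)-7-chloro-2-methyl-5-(propan-2-yl)hept-2-enal; 10 allenylboronic acid pinacol ester
Product: 11 (4S,5Z,7R,8S)-7-(tert-butyldimethylsilyloxy)-10-chloro-5-methyl-8-(propan-2-yl)dec-5-en-1-yn-4-ol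
Conditions: (S)-TRIP phosphoric acid (10 mol %), 4 Å MS, toluene, −20 °C
Reagents that add atoms: none
Why: Chiral-phosphoric-acid-catalysed propargylboration runs as SE2′ through a closed six-membered transition state in which the catalyst binds the boronate oxygen and the formyl hydrogen, so that it delivers the propargyl group to the Si face of C3=O under catalyst control and sets C3 (S).

Step 8
Reactants: 11 (4S,5Z,7R,8S)-7-(tert-butyldimethylsilyloxy)-10-chloro-5-methyl-8-(propan-2-yl)dec-5-en-1-yn-4-ol
Product: 12 (2S)-2-[(2Z,4R,5S)-4-(tert-butyldimethylsilyloxy)-7-chloro-5-(propan-2-yl)hept-2-en-2-yl]-2,3-dihydrofuran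
Conditions: Mo(CO)6 (30 mol %), Me3NO (30 mol %), Et3N–Et2O, rt
Reagents that add atoms: none
Why: In this molybdenum-catalysed endo cycloisomerisation of a 3-butyn-1-ol, the terminal alkyne becomes a metal vinylidene whose electrophilic carbon C10 is attacked by O3, and protodemetallation gives the 2,3-dihydrofuran with C3 untouched.

Step 9
Reactants: 12 (2S)-2-[(2Z,4R,5S)-4-(tert-butyldimethylsilyloxy)-7-chloro-5-(propan-2-yl)hept-2-en-2-yl]-2,3-dihydrofuran
Product: 13 (2S)-2-[(2Z,4R,5S)-4-(tert-butyldimethylsilyloxy)-7-iodo-5-(propan-2-yl)hept-2-en-2-yl]-2,3-dihydrofuran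
Conditions: NaI, NaHCO3, acetone, reflux
Reagents that add atoms: sodium iodide, [Na+].[I-]
Why: Finkelstein exchange (SN2 at primary C9, driven by precipitation of NaCl, with the enol ether kept safe by the buffer) supplies the iodide, the only halide that exchanges cleanly with t-BuLi without radical leakage.

Step 10
Reactants: 13 (2S)-2-[(2Z,4R,5S)-4-(tert-butyldimethylsilyloxy)-7-iodo-5-(propan-2-yl)hept-2-en-2-yl]-2,3-dihydrofuran
Product: 17 (1S,2Z,4R,5S,8E)-4-(tert-butyldimethylsilyloxy)-2,8-dimethyl-5-(propan-2-yl)cyclodeca-2,8-dien-1-ol, via dilithio species 14 (not isolated), via cyclic cuprate 15 (not isolated), via alkenylcopper alkoxide 16 (not isolated)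
Conditions: t-BuLi (3.3 equiv), Et2O–pentane, −78 °C, then THF, −78 → 0 °C; slow cannulation into CuBr·SMe2 (1.05 equiv), Et2O–Me2S, final 2 mM, −78 °C → rt; MeI (excess), DMPU, 0 °C → rt; aq NH4Cl/NH3
Reagents that add atoms: iodomethane, CI
Why: Proposed new method: two-electron iodine–lithium exchange at C9 and deprotonation of the enol-ether C10–H give dilithio species 14, Cu(I) takes up both carbanions as the cyclic Gilman-type cuprate 15, on warming C9 migrates from copper to C10 anti to the lithium-activated C10–O3 bond (1,2-metallate rearrangement) so that O3 leaves as the alkoxide, and the alkenylcopper 16 is methylated by MeI with retention. The closest known reaction types are the intermolecular rearrangement of primary-alkyl(4,5-dihydrofuran-2-yl)cuprates with MeI quench, which gives (E)-4-methylalk-3-en-1-ols, and the closure of medium rings through cyclic diorganocuprates made from dimetallated chains; new is that both copper ligands of the rearrangement sit on one chain. The ten-membered ring forms by one-atom contraction of the eleven-membered cupracycle (Cu, C9, C8, C7, C6, C5, C4, C3, C2, C1, C10), an endo attack on C10 during which the five-membered ring O3–C3–C2–C1=C10 opens, so the strain of a 3,10-oxygen-bridged bicycle is never built up. No stereocentre is created: inversion at the sp2 carbon C10 puts C9 trans and copper, later methyl, cis to C2, which is the E geometry, while C3, C6, C7 and Z-C4=C5 are spectators and the C4 substituent, standing out of the dihydrofuran plane at C3, leads the chain over one face of C1=C10 only. Ring closure has to beat oligomerisation, and this is secured because ligand exchange between cuprates is fast and reversible below the migration temperature, so that at about 2 mM the monomeric chelate 15 should dominate before the irreversible, unimolecular shift. Chemoselectivity rests on the polar pathway (a C9 radical would add 5-exo to C5 of C4=C5, hence iodide plus t-BuLi and no nickel or electron-transfer reagent) and on allylic 1,3-strain with the cis C6 substituent, which holds C3–H in the plane of C4=C5 and so keeps it from competing with C10–H in the lithiation.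

Step 11
Reactants: 17 (1S,2Z,4R,5S,8E)-4-(tert-butyldimethylsilyloxy)-2,8-dimethyl-5-(propan-2-yl)cyclodeca-2,8-dien-1-ol; 18 angelic anhydride
Product: 19 (1S,2Z,4R,5S,8E)-4-(tert-butyldimethylsilyloxy)-2,8-dimethyl-5-(propan-2-yl)cyclodeca-2,8-dien-1-yl (2Z)-2-methylbut-2-enoate
Conditions: LiHMDS, THF, −78 °C; 18, −78 → 0 °C
Reagents that add atoms: none
Why: Acylation of the preformed lithium alkoxide with the anhydride (stereoconservative angeloylation) needs no nucleophilic catalyst, so the addition–elimination path that turns angelate into tiglate is closed, and C3–O is not broken.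

Step 12
Reactants: 19 (1S,2Z,4R,5S,8E)-4-(tert-butyldimethylsilyloxy)-2,8-dimethyl-5-(propan-2-yl)cyclodeca-2,8-dien-1-yl (2Z)-2-methylbut-2-enoate
Product: 20 (1S,2Z,4R,5S,8E)-4-hydroxy-2,8-dimethyl-5-(propan-2-yl)cyclodeca-2,8-dien-1-yl (2Z)-2-methylbut-2-enoate
Conditions: TBAF, AcOH (1:1), THF, 0 °C → rt
Reagents that add atoms: none
Why: In this fluoride-induced desilylation the acetic acid buffer protonates the C6 alkoxide at once, which should suppress acyl migration from O3 and avoids the acid that would trigger transannular cyclisation of the 1,5-diene.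

Step 13
Reactants: 20 (1S,2Z,4R,5S,8E)-4-hydroxy-2,8-dimethyl-5-(propan-2-yl)cyclodeca-2,8-dien-1-yl (2Z)-2-methylbut-2-enoate
Product: 21 (1S,2Z,4R,5S,8E)-4-(acetyloxy)-2,8-dimethyl-5-(propan-2-yl)cyclodeca-2,8-dien-1-yl (2Z)-2-methylbut-2-enoate (target)
Conditions: Ac2O, pyridine, DMAP (cat.), CH2Cl2, 0 °C → rt
Reagents that add atoms: acetic anhydride, CC(=O)OC(C)=O
Why: DMAP-catalysed acetylation of the only free hydroxyl forms the O6–acyl bond with retention at C6, at a temperature far below that of a Cope rearrangement of the ring diene.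

Compound list
1 | 3-methylfuran-2(5H)-one | CC1=CCOC1=O | starting material
2 | 3-methyl-2-(trimethylsilyloxy)furan | Cc1ccoc1O[Si](C)(C)C | intermediate
3 | (E)-4-methylpent-2-enal | CC(C)/C=C/C=O | starting material
4 | (3S)-4-methyl-3-[(2R)-4-methyl-5-oxo-2,5-dihydrofuran-2-yl]pentanal | O=CC[C@@H](C(C)C)[C@H]1OC(=O)C(C)=C1 | intermediate
5 | (5R)-5-[(3S)-1-hydroxy-4-methylpentan-3-yl]-3-methylfuran-2(5H)-one | OCC[C@@H](C(C)C)[C@H]1OC(=O)C(C)=C1 | intermediate
6 | (5R)-5-[(3S)-1-chloro-4-methylpentan-3-yl]-3-methylfuran-2(5H)-one | ClCC[C@@H](C(C)C)[C@H]1OC(=O)C(C)=C1 | intermediate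
7 | (2Z,4R,5S)-7-chloro-4-hydroxy-N-methoxy-N,2-dimethyl-5-(propan-2-yl)hept-2-enamide | ClCC[C@@H](C(C)C)[C@@H](O)/C=C(/C)C(=O)N(C)OC | intermediate
8 | (2Z,4R,5S)-4-(tert-butyldimethylsilyloxy)-7-chloro-N-methoxy-N,2-dimethyl-5-(propan-2-yl)hept-2-enamide | ClCC[C@@H](C(C)C)[C@@H](O[Si](C)(C)C(C)(C)C)/C=C(/C)C(=O)N(C)OC | intermediate
9 | (2Z,4R,5S)-4-(tert-butyldimethylsilyloxy)-7-chloro-2-methyl-5-(propan-2-yl)hept-2-enal | ClCC[C@@H](C(C)C)[C@@H](O[Si](C)(C)C(C)(C)C)/C=C(/C)C=O | intermediate
10 | allenylboronic acid pinacol ester | C=C=CB1OC(C)(C)C(C)(C)O1 | starting material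
11 | (4S,5Z,7R,8S)-7-(tert-butyldimethylsilyloxy)-10-chloro-5-methyl-8-(propan-2-yl)dec-5-en-1-yn-4-ol | ClCC[C@@H](C(C)C)[C@@H](O[Si](C)(C)C(C)(C)C)/C=C(/C)[C@@H](O)CC#C | intermediate
12 | (2S)-2-[(2Z,4R,5S)-4-(tert-butyldimethylsilyloxy)-7-chloro-5-(propan-2-yl)hept-2-en-2-yl]-2,3-dihydrofuran | ClCC[C@@H](C(C)C)[C@@H](O[Si](C)(C)C(C)(C)C)/C=C(/C)[C@@H]1CC=CO1 | intermediate
13 | (2S)-2-[(2Z,4R,5S)-4-(tert-butyldimethylsilyloxy)-7-iodo-5-(propan-2-yl)hept-2-en-2-yl]-2,3-dihydrofuran | ICC[C@@H](C(C)C)[C@@H](O[Si](C)(C)C(C)(C)C)/C=C(/C)[C@@H]1CC=CO1 | intermediate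
14 | C9,C10-dilithio derivative of 13 (lithium at the chain end and at C5 of the dihydrofuran) | [Li]CC[C@@H](C(C)C)[C@@H](O[Si](C)(C)C(C)(C)C)/C=C(/C)[C@@H]1CC=C([Li])O1 | intermediate
15 | lithium salt of the cyclic cuprate with copper bound to C9 and C10 | [Li+].[Cu-]1CC[C@@H](C(C)C)[C@@H](O[Si](C)(C)C(C)(C)C)/C=C(/C)[C@@H]2CC=C1O2 | intermediate
16 | ten-membered C10-alkenylcopper, C3 lithium alkoxide (copper cis to C2) | [Li]O[C@H]1C/C=C(\[Cu])CC[C@@H](C(C)C)[C@@H](O[Si](C)(C)C(C)(C)C)/C=C\1C | intermediate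
17 | (1S,2Z,4R,5S,8E)-4-(tert-butyldimethylsilyloxy)-2,8-dimethyl-5-(propan-2-yl)cyclodeca-2,8-dien-1-ol | O[C@H]1C/C=C(\C)CC[C@@H](C(C)C)[C@@H](O[Si](C)(C)C(C)(C)C)/C=C\1C | intermediate
18 | angelic anhydride, (2Z)-2-methylbut-2-enoic anhydride | C/C=C(/C)C(=O)OC(=O)/C(C)=C\C | starting material
19 | (1S,2Z,4R,5S,8E)-4-(tert-butyldimethylsilyloxy)-2,8-dimethyl-5-(propan-2-yl)cyclodeca-2,8-dien-1-yl (2Z)-2-methylbut-2-enoate | C/C=C(/C)C(=O)O[C@H]1C/C=C(\C)CC[C@@H](C(C)C)[C@@H](O[Si](C)(C)C(C)(C)C)/C=C\1C | intermediate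
20 | (1S,2Z,4R,5S,8E)-4-hydroxy-2,8-dimethyl-5-(propan-2-yl)cyclodeca-2,8-dien-1-yl (2Z)-2-methylbut-2-enoate | C/C=C(/C)C(=O)O[C@H]1C/C=C(\C)CC[C@@H](C(C)C)[C@@H](O)/C=C\1C | intermediate
21 | (1S,2Z,4R,5S,8E)-4-(acetyloxy)-2,8-dimethyl-5-(propan-2-yl)cyclodeca-2,8-dien-1-yl (2Z)-2-methylbut-2-enoate | C/C=C(/C)C(=O)O[C@H]1C/C=C(\C)CC[C@@H](C(C)C)[C@@H](OC(C)=O)/C=C\1C | target

Total step count: 13. Longest linear sequence: 13 steps (from 1).

Steps most likely to fail

**Step 10 (Proposed new method).** Several processes could defeat it: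
- oligomerisation through cuprates that bind C9 and C10 of different molecules;
- proton transfer that quenches C9–Li while C10–H is being lithiated;
- migration of the silyl group from O6 to the C9 carbanion;
- a 1,2-shift too slow to outrun thermal decay of the alkylcuprate.

The fallback closes the same C9–C10 bond by known cross-coupling; it sets out from 11 and comes back at 17. Compound 11 is silylated (TESCl, imidazole) to the triethylsilyl ether F1. Its lithium acetylide is methylated (n-BuLi, then MeI) to the but-2-ynyl compound F2. Hydrozirconation with an excess of Cp2Zr(H)Cl, under which zirconium settles next to the methyl group, followed by iodinolysis gives the (E)-alkenyl iodide F3. Finkelstein exchange gives the alkyl iodide F4. Zinc insertion (Zn, LiCl, THF) touches only the sp3 C–I bond and gives the alkylzinc iodide F5. Under palladium catalysis at high dilution (Negishi coupling, retention at C10) this closes to the ring bis-silyl ether F6. Buffered HF·pyridine removes only the triethylsilyl group and gives 17.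

**Step 2.** The risk is poor or reversed simple diastereoselection at C6, while C7 remains under catalyst control. The fallback makes the sequence stereoconvergent; it sets out from 2 and 3 and comes back at 6. The addition is run under whichever conditions are most selective, and the C6-epimeric aldehyde F7 is reduced in the same flask to the C6-epimeric alcohol F8. Chlorination as in step 3 gives the C6-epimeric chloride F9, and aminolysis as in step 4 gives the (4S)-hydroxy amide F10. Methanesulfonic anhydride and Et3N convert it into the allylic mesylate F11. This is displaced from the rear by the cis-disposed amide carbonyl oxygen to give the iminium lactone F12. Aqueous hydrolysis gives 6 with C6 inverted.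

**Step 4.** The risk is reclosure of the Z-γ-hydroxy amide to the butenolide before silylation, or 1,4-addition of the aluminium amide. The fallback avoids the acyl oxidation level; it sets out from 6 and comes back at 9. An excess of DIBAL-H reduces the lactone to the Z-enediol F13. TBSOTf and 2,6-lutidine give the bis-silyl ether F14. Buffered HF·pyridine frees only the primary allylic alcohol F15. MnO2 oxidises it to 9.

Further compounds
F1 | step 10 | (4S,5Z,7R,8S)-7-(tert-butyldimethylsilyloxy)-10-chloro-5-methyl-8-(propan-2-yl)-4-(triethylsilyloxy)dec-5-en-1-yne | ClCC[C@@H](C(C)C)[C@@H](O[Si](C)(C)C(C)(C)C)/C=C(/C)[C@@H](O[Si](CC)(CC)CC)CC#C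
F2 | step 10 | C-methylated alkyne, (5S,6Z,8R,9S)-8-(tert-butyldimethylsilyloxy)-11-chloro-6-methyl-9-(propan-2-yl)-5-(triethylsilyloxy)undec-6-en-2-yne | ClCC[C@@H](C(C)C)[C@@H](O[Si](C)(C)C(C)(C)C)/C=C(/C)[C@@H](O[Si](CC)(CC)CC)CC#CC
F3 | step 10 | (E)-alkenyl iodide with primary chloride (iodine at C10 trans to C2) | ClCC[C@@H](C(C)C)[C@@H](O[Si](C)(C)C(C)(C)C)/C=C(/C)[C@@H](O[Si](CC)(CC)CC)C/C=C(\C)I
F4 | step 10 | (E)-alkenyl iodide with primary iodide | ICC[C@@H](C(C)C)[C@@H](O[Si](C)(C)C(C)(C)C)/C=C(/C)[C@@H](O[Si](CC)(CC)CC)C/C=C(\C)I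
F5 | step 10 | C9 alkylzinc iodide bearing the (E)-alkenyl iodide | I[Zn]CC[C@@H](C(C)C)[C@@H](O[Si](C)(C)C(C)(C)C)/C=C(/C)[C@@H](O[Si](CC)(CC)CC)C/C=C(\C)I
F6 | step 10 | triethylsilyl ether of 17 | CC[Si](CC)(CC)O[C@H]1C/C=C(\C)CC[C@@H](C(C)C)[C@@H](O[Si](C)(C)C(C)(C)C)/C=C\1C
F7 | step 2 | (3S)-4-methyl-3-[(2S)-4-methyl-5-oxo-2,5-dihydrofuran-2-yl]pentanal | O=CC[C@@H](C(C)C)[C@@H]1OC(=O)C(C)=C1
F8 | step 2 | (5S)-5-[(3S)-1-hydroxy-4-methylpentan-3-yl]-3-methylfuran-2(5H)-one | OCC[C@@H](C(C)C)[C@@H]1OC(=O)C(C)=C1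
F9 | step 2 | (5S)-5-[(3S)-1-chloro-4-methylpentan-3-yl]-3-methylfuran-2(5H)-one | ClCC[C@@H](C(C)C)[C@@H]1OC(=O)C(C)=C1
F10 | step 2 | (2Z,4S,5S)-7-chloro-4-hydroxy-N-methoxy-N,2-dimethyl-5-(propan-2-yl)hept-2-enamide | ClCC[C@@H](C(C)C)[C@H](O)/C=C(/C)C(=O)N(C)OC
F11 | step 2 | methanesulfonate of F10 | ClCC[C@@H](C(C)C)[C@H](OS(C)(=O)=O)/C=C(/C)C(=O)N(C)OC
F12 | step 2 | (5R)-iminium lactone methanesulfonate | ClCC[C@@H](C(C)C)[C@H]1OC(=[N+](C)OC)C(C)=C1.CS(=O)(=O)[O-]
F13 | step 4 | (2Z,4R,5S)-7-chloro-2-methyl-5-(propan-2-yl)hept-2-ene-1,4-diol | ClCC[C@@H](C(C)C)[C@@H](O)/C=C(/C)CO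
F14 | step 4 | bis(tert-butyldimethylsilyl) ether of F13 | ClCC[C@@H](C(C)C)[C@@H](O[Si](C)(C)C(C)(C)C)/C=C(/C)CO[Si](C)(C)C(C)(C)C
F15 | step 4 | (2Z,4R,5S)-4-(tert-butyldimethylsilyloxy)-7-chloro-2-methyl-5-(propan-2-yl)hept-2-en-1-ol | ClCC[C@@H](C(C)C)[C@@H](O[Si](C)(C)C(C)(C)C)/C=C(/C)CO
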